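- In a one-step world every initiator begins one chain, so the average length is the share of free monomer taken up times the charge ratio: 50.0 for ash and birch, free monomer charged per initiator charged.

| setting | delta | eta | ash | birch |
|---|---|---|---|---|
| free monomer | 11 mM | 11 mM | 11 mM | 11 mM |
| initiator | 0.11 mM | 0.17 mM | 0.22 mM | 0.22 mM |
| remark | run made earlier | run made earlier |  |  |
| time |  |  | 2.0 min | 6.0 min |

| run | time / s | monomer in chains / % | free monomer / % |
|---|---|---|---|
| delta | 10.0 | 1.1 | 100.3 |
| delta | 20.0 | 2.7 | 98.5 |
| delta | 40.0 | 8.8 | 91.5 |
| delta | 80.0 | 24.7 | 75.2 |
| eta | 10.0 | 1.0 | 98.6 |
| eta | 20.0 | 4.1 | 95.9 |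
| eta | 40.0 | 13.7 | 87.2 |
| eta | 80.0 | 35.3 | 64.2 |

(readings scatter by 0.5 percentage points)

- the average divides the monomer in chains by the number of chains begun, living and dead together
- what was read earlier has a scatter of 0.5 percentage points, one standard deviation
- the earlier runs do not show the number of chains; that part of a forecast is a guess

- which of the two ends with the longer chains by the average number of monomer units in a chain (chains begun, living or dead) ("neither" if they lie within 10 %) (ash / birch / neither)
- average number of monomer units in a chain (chains begun, living or dead) at the end, ash
- average number of monomer units in a chain (chains begun, living or dead) at the end, birch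

- That product, the full-charge length (the theoretical degree of polymerisation), is your floor: if fewer initiators begin chains, the same uptake sits on fewer chains. Complete uptake caps the floor at the ratio.
- To raise its lower bound, read the last interval: the logarithm of free monomer falls at 0.00490 s⁻¹ in delta and 0.00766 s⁻¹ in eta, as read. Their ratio, 1.56, matches the initiator ratio, 1.55, so scale eta to 0.00991 s⁻¹ for ash and birch.
- Ash and birch hold more initiator than eta, so assume they keep no more free monomer than eta's 64.2 % at 80.0 s. If that rate at least holds from then on and chains survive, free monomer is at most 43.2 % in ash and 4.01 % in birch.
- The floor therefore lies between 28.4 and 50.0 for ash, and between 48.0 and 50.0 for birch. The real length stands above the floor by as much as the share of initiator that begins no chain allows, and the earlier runs do not show that share, but I back birch, which has more time on the same charge.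
- The forecast says birch, with 34 for ash and 49 for birch, both inside these brackets: “Chain number is assumed”.
- The flask gives birch, with 71.8 for ash and 96.2 for birch.

    initiator → spent initiator A (k = 4.40 × 10⁻⁶ s⁻¹)
    free monomer + initiator → spent initiator B (k = 0.410 L mol⁻¹ s⁻¹)
    free monomer + initiator → living end + monomer in chains (k = 0.820 L mol⁻¹ s⁻¹)
    free monomer + living end → monomer in chains + living end, rate k4*[living end]*[free monomer] (k = 130 L mol⁻¹ s⁻¹)

- In ash, initiator fell to 48.8 % of its charge at 1.00 min and 32.2 % at 2.00 min, while living ends reached 0.0993 mM and free monomer fell to 34.7 % of its charge. In birch, free monomer, the limiting reagent, stood at 1.12 % of its charge at 6.00 min, with initiator at 23.2 % of its own and living ends at 0.113 mM. Ash's full-charge length of 32.4 stands against 71.8, with living ends equal to 45.2 % of the initiator charge.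
- A neighbour of ash, charged with 27 mM of free monomer and read at the same time, has a ratio of 123, and its uptake of 79.7 % gives a floor of 97.9. The computed length is 164, with living ends at 0.132 mM.

The runs are simulated on assumed constants; noise was put on by code.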